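The route rests on a hidden symmetric unit. Counting from the sp carbon attached to C6' of cyclohexene ring A through to C5 of the furanone ring gives twelve chain carbons. These map onto a C2-symmetric 3,10-dimethyldodeca-3,5,7,9-tetraene-1,11-diyne. One terminus survives as the ring A alkyne and the other becomes the C5=CH ylidene pair. In one flask the mono-silylated diyne is coupled to the ring A enol triflate (C6'–C bond) and freed by fluoride. It is then coupled to a (Z)-β-iodoacrylic acid bearing the ring B triol (C4–C5 bond) and lactonised (O1–C5 bond). All three precursors carry free hydroxyls, so this operation ends at the target.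

Key step: step 21

Remark on numbering and configuration: ring B atoms carry carotenoid numbers (C1 = CMe2, C3 = CHOH, C5 = C(OH)CH3, C6 = carbinol carbon bearing the side chain). The target is read as 3S,5R,6R in ring B and 3'R in ring A. This means 5-OH is trans to both 3-OH and 6-OH, and the ylidene at furanone C5 is Z.

Remark on design: the hydroxyl of 1 is masked before enolisation. The two alkyne termini of the diyne are told apart by joining a silylated and an unsilylated half, both made from dienyl iodide 24, so no statistical desilylation is needed. Compounds 24 to 32 are handled under argon with exclusion of light.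

Step 1
Reactants: 1 (4R,6R)-actinol
Product: 2 (4R,6R)-4-(tert-butyldimethylsilyloxy)-2,2,6-trimethylcyclohexan-1-one
Conditions: TBSCl, imidazole, DMF, rt
Reagents that add atoms: tert-butyldimethylsilyl chloride, CC(C)(C)[Si](C)(C)Cl
Why: Imidazole-promoted silylation of the only hydroxyl removes the acidic O–H before strong base is used and touches neither stereocentre.

Step 2
Reactants: 2 silyl ether of actinol
Product: 4 (4R)-4-(tert-butyldimethylsilyloxy)-2,6,6-trimethylcyclohex-1-en-1-yl trifluoromethanesulfonate, via lithium enolate 3 (not isolated)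
Conditions: LiN(iPr)2, THF, -78 °C; PhNTf2, -78 °C to rt
Reagents that add atoms: N-phenylbis(trifluoromethanesulfonimide), O=S(=O)(N(c1ccccc1)S(=O)(=O)C(F)(F)F)C(F)(F)F
Why: The ketone can enolise only towards the CH(CH3) carbon, so a single enolate forms and is trapped on oxygen (enol triflate formation), which erases that stereocentre on purpose while the carbinol centre stays R.

Step 3
Reactants: 4 silylated enol triflate
Product: 5 (4R)-4-hydroxy-2,6,6-trimethylcyclohex-1-en-1-yl trifluoromethanesulfonate (ring A enol triflate)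
Conditions: HF·pyridine, pyridine, THF, 0 °C to rt
Reagents that add atoms: none
Why: Acidic fluoride cleaves the Si–O bond and leaves the vinyl triflate alone, whereas a basic fluoride source could attack sulfur.

Step 4
Reactants: 4 silylated enol triflate
Product: 6 methyl (4R)-4-(tert-butyldimethylsilyloxy)-2,6,6-trimethylcyclohex-1-ene-1-carboxylate
Conditions: Pd(OAc)2 (5 mol%), PPh3 (10 mol%), CO (1 atm), MeOH, Et3N, DMF, rt to 40 °C
Reagents that add atoms: carbon monoxide, [C-]#[O+]; methanol, CO
Why: Palladium-catalysed alkoxycarbonylation of an enol triflate (oxidative addition, CO insertion, methanolysis of the acylpalladium) installs the future C7 carbon on ring B C6.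

Step 5
Reactants: 6 unsaturated ester
Product: 7 [(4R)-4-(tert-butyldimethylsilyloxy)-2,6,6-trimethylcyclohex-1-en-1-yl]methanol
Conditions: iBu2AlH (2.5 equiv), CH2Cl2, -78 to 0 °C; aq potassium sodium tartrate
Reagents that add atoms: none
Why: 1,2-Reduction of the conjugated ester by iBu2AlH gives the allylic alcohol needed as the handle for the epoxidation and does not affect the silyl ether.

Step 6
Reactants: 7 allylic alcohol
Product: 8 [(1S,4S,6S)-4-(tert-butyldimethylsilyloxy)-2,2,6-trimethyl-7-oxabicyclo[4.1.0]heptan-1-yl]methanol (oxirane cis to the silyloxy group)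
Conditions: Ti(OiPr)4 (0.2 equiv), diethyl L-(+)-tartrate (0.25 equiv), tBuOOH (decane), 4 Å MS, CH2Cl2, -20 °C
Reagents that add atoms: tert-butyl hydroperoxide, CC(C)(C)OO
Why: In this Sharpless asymmetric epoxidation of a tetrasubstituted allylic alcohol the L-(+)-tartrate titanium complex binds the CH2OH group and delivers oxygen to the alkene face that also carries the C3 silyloxy group, so reagent control sets ring B C5 and C6 together.

Step 7
Reactants: 8 syn-epoxy alcohol
Product: 9 (1S,2R,4S)-4-(tert-butyldimethylsilyloxy)-1-(hydroxymethyl)-2,6,6-trimethylcyclohexane-1,2-diol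
Conditions: HClO4 (cat), THF/H2O, 0 °C, short contact
Reagents that add atoms: water, O
Why: In this acid-catalysed epoxide hydrolysis with trans-diaxial (Fürst–Plattner) opening, water attacks C5 from the face opposite the oxirane oxygen because C6 is neopentyl next to C1 and deactivated by its CH2OH group, so C5 is inverted to R, the C6–O bond is kept, and 5-OH ends trans to both 6-OH and the C3 oxygen.

Step 8
Reactants: 9 silylated tetraol
Product: 10 (1R,2R,4S)-4-(tert-butyldimethylsilyloxy)-1,2-dihydroxy-2,6,6-trimethylcyclohexane-1-carbaldehyde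
Conditions: IBX (1.5 equiv), DMSO, rt; used at once
Reagents that add atoms: none
Why: IBX oxidises the only oxidisable alcohol, does not normally cleave glycols at room temperature, and works without base, which avoids retro-aldol opening of the β-hydroxy aldehyde.

Step 9
Reactants: 10 α-hydroxy aldehyde
Product: 11 (1R,2R,4S)-4-(tert-butyldimethylsilyloxy)-1-[(E)-2-iodoethenyl]-2,6,6-trimethylcyclohexane-1,2-diol
Conditions: CrCl2 (8 equiv), CHI3 (3 equiv), THF, 0 °C to rt, dark
Reagents that add atoms: iodoform, IC(I)I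
Why: In the Takai olefination the gem-dichromium species made from CHI3 and CrCl2 adds to the aldehyde and eliminates to the (E)-iodoalkene, a preference that bulky aldehydes reinforce, and the non-basic reagent tolerates the free tertiary hydroxyls as chromium alkoxides.

Step 10
Reactants: 12 ethyl 3-(trimethylsilyl)propiolate
Product: 13 ethyl (E)-2-(tributylstannyl)-3-(trimethylsilyl)prop-2-enoate (silicon cis to the ester)
Conditions: Bu3SnH (slow addition), Pd(PPh3)4 (2 mol%), THF, 0 °C to rt
Reagents that add atoms: tributyltin hydride, CCCC[SnH](CCCC)CCCC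
Why: Palladium-catalysed hydrostannation of a 2-alkynoate is a syn H–Sn addition that sends hydride to the electrophilic β-carbon and tin to the α-carbon, away from the bulky silyl group, which fixes silicon cis to the ester.

Step 11
Reactants: 11 ring B vinyl iodide; 13 α-stannyl β-silyl acrylate
Product: 14 ethyl (2Z)-2-{(E)-2-[(1R,2R,4S)-4-(tert-butyldimethylsilyloxy)-1,2-dihydroxy-2,6,6-trimethylcyclohexyl]ethenyl}-3-(trimethylsilyl)prop-2-enoate
Conditions: Pd2(dba)3 (2.5 mol%), AsPh3 (20 mol%), CuI (20 mol%), DMF, rt to 45 °C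
Reagents that add atoms: none
Why: The copper-assisted Stille coupling of an alkenyl iodide with an α-stannyl acrylate proceeds with retention at both sp2 carbons, so the C7=C8 alkene stays E and silicon stays cis to the ester, and the neutral medium spares the diol, the silyl ether and the vinylsilane.

Step 12
Reactants: 14 dienyl silane
Product: 15 ethyl (2Z)-2-{(E)-2-[(1R,2R,4S)-4-(tert-butyldimethylsilyloxy)-1,2-dihydroxy-2,6,6-trimethylcyclohexyl]ethenyl}-3-iodoprop-2-enoate
Conditions: NIS (1.1 equiv), 2,6-lutidine (0.5 equiv), (CF3)2CHOH, 0 °C, dark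
Reagents that add atoms: N-iodosuccinimide, O=C1CCC(=O)N1I
Why: In this electrophilic ipso-iododesilylation iodonium attack at the silicon-bearing carbon gives a β-silyl-stabilised cation that loses silicon after least-motion rotation, which in a polar, poorly nucleophilic solvent means retention, so iodine ends cis to the ester as the later lactonisation requires.

Step 13
Reactants: 15 silylated iodo ester
Product: 16 ethyl (2Z)-3-iodo-2-{(E)-2-[(1R,2R,4S)-1,2,4-trihydroxy-2,6,6-trimethylcyclohexyl]ethenyl}prop-2-enoate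
Conditions: HF·pyridine, pyridine, THF, 0 °C to rt
Reagents that add atoms: none
Why: Pyridine-buffered HF removes the secondary silyl ether through Si–F bond formation under conditions that leave the vinyl iodide, the ester and the tertiary carbinols untouched.

Step 14
Reactants: 16 iodo ester triol
Product: 18 (2Z)-3-iodo-2-{(E)-2-[(1R,2R,4S)-1,2,4-trihydroxy-2,6,6-trimethylcyclohexyl]ethenyl}prop-2-enoic acid (iodo acid), via lithium carboxylate 17 (not isolated)
Conditions: LiOH, THF/H2O, 0 °C to rt; 1 M HCl to pH 3, EtOAc extraction, dark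
Reagents that add atoms: lithium hydroxide, [Li+].[OH-]
Why: This is a plain saponification, safe because the β-iodoacrylate has no α-hydrogen and so cannot lose HI, and because the E alkene holds the ring B hydroxyls out of reach of the carboxyl group.

Step 15
Reactants: 19 (E)-3-methylpent-2-en-4-yn-1-ol
Product: 22 (E)-3-methyl-5-(trimethylsilyl)pent-2-en-4-yn-1-ol, via dilithio salt 20 (not isolated), via doubly silylated enynol 21 (not isolated)
Conditions: n-BuLi (2.1 equiv), THF, -78 to 0 °C; TMSCl (2.2 equiv); 1 M aq HCl (cat), rt, brief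
Reagents that add atoms: chlorotrimethylsilane, C[Si](C)(C)Cl
Why: Double deprotonation and double silylation followed by mild acid exploits the much greater lability of the O–Si bond over the alkynyl C–Si bond, and the E alkene is not involved.

Step 16
Reactants: 22 silylated enynol
Product: 23 (E)-3-methyl-5-(trimethylsilyl)pent-2-en-4-ynal
Conditions: MnO2 (activated, excess), CH2Cl2, rt
Reagents that add atoms: none
Why: MnO2 oxidises the allylic alcohol selectively and under neutral conditions, which keeps the alkene geometry and the alkynylsilane.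

Step 17
Reactants: 23 enynal
Product: 24 [(3E,5E)-6-iodo-3-methylhexa-3,5-dien-1-yn-1-yl]trimethylsilane
Conditions: CrCl2 (6 equiv), CHI3 (2 equiv), THF, 0 °C, dark
Reagents that add atoms: iodoform, IC(I)I
Why: Takai olefination of the enal adds the sixth chain carbon of each half as an (E)-iodoalkene and tolerates the silyl alkyne.

Step 18
Reactants: 24 silylated dienyl iodide
Product: 26 trimethyl[(3E,5E)-3-methyl-6-(tributylstannyl)hexa-3,5-dien-1-yn-1-yl]silane, via dienyllithium 25 (not isolated)
Conditions: n-BuLi (1.05 equiv), Et2O, -78 °C; Bu3SnCl, -78 °C to rt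
Reagents that add atoms: tributyltin chloride, CCCC[Sn](Cl)(CCCC)CCCC
Why: Iodine–lithium exchange on an alkenyl iodide is fast at low temperature and configurationally retentive, and the alkenyllithium is stannylated before it can isomerise or be alkylated.

Step 19
Reactants: 24 silylated dienyl iodide
Product: 27 (1E,3E)-1-iodo-4-methylhexa-1,3-dien-5-yne
Conditions: K2CO3 (0.2 equiv), MeOH/THF, 0 °C to rt, dark; kept in solution
Reagents that add atoms: none
Why: Carbonate-catalysed methanolysis removes the alkynyl silyl group, and the alkenyl iodide is inert to this mild base.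

Step 20
Reactants: 26 silylated dienylstannane; 27 unsilylated dienyl iodide
Product: 28 trimethyl[(3E,5E,7E,9E)-3,10-dimethyldodeca-3,5,7,9-tetraene-1,11-diyn-1-yl]silane (mono-silylated diyne)
Conditions: Pd2(dba)3 (2.5 mol%), AsPh3 (10 mol%), NMP, rt, dark
Reagents that add atoms: none
Why: The Stille coupling forms the central C6–C7 bond with retention at both sp2 carbons, and because neither base nor copper is present no acetylide can form, so the free alkyne and the alkynylsilane are both spectators.

Step 21
Reactants: 5 ring A enol triflate; 28 mono-silylated diyne; 18 iodo acid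
Product: 32 target butenolide, via silyl-capped ring A polyenediyne 29 (not isolated), via terminal alkyne 30 (not isolated), via enynoic acid 31 (not isolated)
Conditions: 5 (1.05 equiv), 28 (1.0 equiv), Pd(PPh3)4 (5 mol%), CuI (10 mol%), Et3N, degassed DMF, rt to 45 °C, dark; TBAF (1.05 equiv, THF), 0 °C; 18 (1.0 equiv), Et3N, fresh Pd(PPh3)4 (3 mol%), rt; chromatography in the dark
Reagents that add atoms: none
Why: Zerovalent palladium inserts into the C–OTf bond of 5, the copper acetylide of the free terminus of 28 transmetalates and reductive elimination forms the C6'–alkyne bond (29), while the silyl cap keeps the other terminus silent. Fluoride then removes the cap (30), and because the β-iodoacrylic acid 18 adds oxidatively far faster than any residual hindered triflate, the second Sonogashira cycle forms the furanone C4–C5 bond with retention and gives the (Z)-2-en-4-ynoic acid 31. Its carboxylate, held cis to the alkyne, attacks the metal-activated triple bond at the proximal carbon in a 5-exo-dig closure (O1–C5), and protodemetalation releases the furanone ring. Anti addition of oxygen and metal places the polyene chain cis to O1, which is the (Z)-ylidene geometry of the target, no stereocentre is created and the four carbinol centres are untouched. The closest known reaction types are the tandem Sonogashira–lactonisation of (Z)-3-iodoalk-2-enoic acids and sequential Sonogashira couplings with desilylation in the same flask. Apart from its cap 28 is C2-symmetric, so either end may serve either partner, the cis iodo acid geometry favours 5-exo over 6-endo closure, and the amine medium tolerates all free hydroxyls.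

Compound list
1 | (4R,6R)-4-hydroxy-2,2,6-trimethylcyclohexan-1-one (actinol) | CC1(C)C[C@H](O)C[C@@H](C)C1=O | starting material
2 | (4R,6R)-4-(tert-butyldimethylsilyloxy)-2,2,6-trimethylcyclohexan-1-one | CC1(C)C[C@H](O[Si](C)(C)C(C)(C)C)C[C@@H](C)C1=O | intermediate
3 | lithium (4R)-4-(tert-butyldimethylsilyloxy)-2,6,6-trimethylcyclohex-1-en-1-olate | [Li+].CC1=C([O-])C(C)(C)C[C@H](O[Si](C)(C)C(C)(C)C)C1 | intermediate
4 | (4R)-4-(tert-butyldimethylsilyloxy)-2,6,6-trimethylcyclohex-1-en-1-yl trifluoromethanesulfonate | CC1=C(OS(=O)(=O)C(F)(F)F)C(C)(C)C[C@H](O[Si](C)(C)C(C)(C)C)C1 | intermediate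
5 | (4R)-4-hydroxy-2,6,6-trimethylcyclohex-1-en-1-yl trifluoromethanesulfonate | CC1=C(OS(=O)(=O)C(F)(F)F)C(C)(C)C[C@H](O)C1 | intermediate
6 | methyl (4R)-4-(tert-butyldimethylsilyloxy)-2,6,6-trimethylcyclohex-1-ene-1-carboxylate | CC1=C(C(=O)OC)C(C)(C)C[C@H](O[Si](C)(C)C(C)(C)C)C1 | intermediate
7 | [(4R)-4-(tert-butyldimethylsilyloxy)-2,6,6-trimethylcyclohex-1-en-1-yl]methanol | CC1=C(CO)C(C)(C)C[C@H](O[Si](C)(C)C(C)(C)C)C1 | intermediate
8 | [(1S,4S,6S)-4-(tert-butyldimethylsilyloxy)-2,2,6-trimethyl-7-oxabicyclo[4.1.0]heptan-1-yl]methanol | OC[C@@]12C(C)(C)C[C@H](O[Si](C)(C)C(C)(C)C)C[C@]1(C)O2 | intermediate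
9 | (1S,2R,4S)-4-(tert-butyldimethylsilyloxy)-1-(hydroxymethyl)-2,6,6-trimethylcyclohexane-1,2-diol | OC[C@@]1(O)C(C)(C)C[C@H](O[Si](C)(C)C(C)(C)C)C[C@@]1(C)O | intermediate
10 | (1R,2R,4S)-4-(tert-butyldimethylsilyloxy)-1,2-dihydroxy-2,6,6-trimethylcyclohexane-1-carbaldehyde | O=C[C@@]1(O)C(C)(C)C[C@H](O[Si](C)(C)C(C)(C)C)C[C@@]1(C)O | intermediate
11 | (1R,2R,4S)-4-(tert-butyldimethylsilyloxy)-1-[(E)-2-iodoethenyl]-2,6,6-trimethylcyclohexane-1,2-diol | I/C=C/[C@@]1(O)C(C)(C)C[C@H](O[Si](C)(C)C(C)(C)C)C[C@@]1(C)O | intermediate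
12 | ethyl 3-(trimethylsilyl)propiolate | CCOC(=O)C#C[Si](C)(C)C | starting material
13 | ethyl (E)-2-(tributylstannyl)-3-(trimethylsilyl)prop-2-enoate | CCOC(=O)/C(=C\[Si](C)(C)C)[Sn](CCCC)(CCCC)CCCC | intermediate
14 | ethyl (2Z)-2-{(E)-2-[(1R,2R,4S)-4-(tert-butyldimethylsilyloxy)-1,2-dihydroxy-2,6,6-trimethylcyclohexyl]ethenyl}-3-(trimethylsilyl)prop-2-enoate | C[Si](C)(C)/C=C(\C(=O)OCC)/C=C/[C@@]1(O)C(C)(C)C[C@H](O[Si](C)(C)C(C)(C)C)C[C@@]1(C)O | intermediate
15 | ethyl (2Z)-2-{(E)-2-[(1R,2R,4S)-4-(tert-butyldimethylsilyloxy)-1,2-dihydroxy-2,6,6-trimethylcyclohexyl]ethenyl}-3-iodoprop-2-enoate | I/C=C(\C(=O)OCC)/C=C/[C@@]1(O)C(C)(C)C[C@H](O[Si](C)(C)C(C)(C)C)C[C@@]1(C)O | intermediate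
16 | ethyl (2Z)-3-iodo-2-{(E)-2-[(1R,2R,4S)-1,2,4-trihydroxy-2,6,6-trimethylcyclohexyl]ethenyl}prop-2-enoate | I/C=C(\C(=O)OCC)/C=C/[C@@]1(O)C(C)(C)C[C@H](O)C[C@@]1(C)O | intermediate
17 | lithium salt of iodo acid 18 | [Li+].I/C=C(\C(=O)[O-])/C=C/[C@@]1(O)C(C)(C)C[C@H](O)C[C@@]1(C)O | intermediate
18 | (2Z)-3-iodo-2-{(E)-2-[(1R,2R,4S)-1,2,4-trihydroxy-2,6,6-trimethylcyclohexyl]ethenyl}prop-2-enoic acid | I/C=C(\C(=O)O)/C=C/[C@@]1(O)C(C)(C)C[C@H](O)C[C@@]1(C)O | intermediate
19 | (E)-3-methylpent-2-en-4-yn-1-ol | C#C/C(C)=C/CO | starting material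
20 | dilithio salt of 19 (lithium alkoxide and lithium acetylide) | [Li]C#C/C(C)=C/CO[Li] | intermediate
21 | trimethyl{[(E)-3-methyl-5-(trimethylsilyl)pent-2-en-4-yn-1-yl]oxy}silane | C[Si](C)(C)C#C/C(C)=C/CO[Si](C)(C)C | intermediate
22 | (E)-3-methyl-5-(trimethylsilyl)pent-2-en-4-yn-1-ol | C[Si](C)(C)C#C/C(C)=C/CO | intermediate
23 | (E)-3-methyl-5-(trimethylsilyl)pent-2-en-4-ynal | C[Si](C)(C)C#C/C(C)=C/C=O | intermediate
24 | [(3E,5E)-6-iodo-3-methylhexa-3,5-dien-1-yn-1-yl]trimethylsilane | C[Si](C)(C)C#C/C(C)=C/C=C/I | intermediate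
25 | [(1E,3E)-4-methyl-6-(trimethylsilyl)hexa-1,3-dien-5-yn-1-yl]lithium | C[Si](C)(C)C#C/C(C)=C/C=C/[Li] | intermediate
26 | trimethyl[(3E,5E)-3-methyl-6-(tributylstannyl)hexa-3,5-dien-1-yn-1-yl]silane | C[Si](C)(C)C#C/C(C)=C/C=C/[Sn](CCCC)(CCCC)CCCC | intermediate
27 | (1E,3E)-1-iodo-4-methylhexa-1,3-dien-5-yne | C#C/C(C)=C/C=C/I | intermediate
28 | trimethyl[(3E,5E,7E,9E)-3,10-dimethyldodeca-3,5,7,9-tetraene-1,11-diyn-1-yl]silane | C#C/C(C)=C/C=C/C=C/C=C(C)/C#C[Si](C)(C)C | intermediate
29 | (1R)-4-[(3E,5E,7E,9E)-3,10-dimethyl-12-(trimethylsilyl)dodeca-3,5,7,9-tetraene-1,11-diyn-1-yl]-3,5,5-trimethylcyclohex-3-en-1-ol | CC1=C(C#C/C(C)=C/C=C/C=C/C=C(C)/C#C[Si](C)(C)C)C(C)(C)C[C@H](O)C1 | intermediate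
30 | (1R)-4-[(3E,5E,7E,9E)-3,10-dimethyldodeca-3,5,7,9-tetraene-1,11-diyn-1-yl]-3,5,5-trimethylcyclohex-3-en-1-ol | CC1=C(C#C/C(C)=C/C=C/C=C/C=C(C)/C#C)C(C)(C)C[C@H](O)C1 | intermediate
31 | (2Z)-2-en-4-ynoic acid in which the terminal alkyne carbon of 30 has replaced the iodine of 18 | CC1=C(C#C/C(C)=C/C=C/C=C/C=C(C)/C#C/C=C(\C(=O)O)/C=C/[C@@]2(O)C(C)(C)C[C@H](O)C[C@@]2(C)O)C(C)(C)C[C@H](O)C1 | intermediate
32 | (5Z)-3-{(E)-2-[(1R,2R,4S)-1,2,4-trihydroxy-2,6,6-trimethylcyclohexyl]ethenyl}-5-{(2E,4E,6E,8E)-11-[(4R)-4-hydroxy-2,6,6-trimethylcyclohex-1-en-1-yl]-2,9-dimethylundeca-2,4,6,8-tetraen-10-yn-1-ylidene}furan-2(5H)-one | CC1=C(C#C/C(C)=C/C=C/C=C/C=C(C)/C=C2C=C(/C=C/[C@@]3(O)C(C)(C)C[C@H](O)C[C@@]3(C)O)C(=O)O/2)C(C)(C)C[C@H](O)C1 | target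

Total step count: 21.
Longest linear sequence: 13 steps (1, 2, 4, 5, 6, 7, 8, 9, 11, 12, 13, 14, 21).

Steps most likely to fail

Step 21. Several things could go wrong in the crowded one-pot medium.
- The hindered triflate may couple incompletely before the fluoride is added.
- The terminal alkynes may dimerise oxidatively.
- The lactonisation may stall at the open enynoic acid or drift towards 6-endo closure.
- The polyene may isomerise.

The fallback sets out from 5 and 28 and comes back at 32, with the three events separated. Compounds 5 and 28 are coupled under the same Pd(PPh3)4/CuI/Et3N conditions and 29 is isolated. K2CO3 in MeOH gives isolated 30. Sonogashira coupling of 30 with the iodo ester 16 instead of the acid gives the ethyl enynoate F1. LiOH saponification gives the enynoic acid 31. A separate AgNO3-catalysed 5-exo-dig lactonisation in the dark then delivers 32.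

Step 12. Ipso attack on the electron-poor vinylsilane may be slow. Capture of an iodonium ion on the C7=C8 alkene by the C5 hydroxyl (5-endo iodoetherification) could then compete, as could erosion of double-bond geometry. The fallback sets out from 14 and comes back at 16, and it removes the internal nucleophiles before iodine is introduced. TMSOTf and 2,6-lutidine convert 14 into the bis(trimethylsilyl) ether F2. NIS in MeCN gives the fully silylated iodo ester F3. HF·pyridine then strips all three silyl ethers at once to give 16.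

Step 9. Addition of the bulky gem-dichromium reagent to the neopentyl α-hydroxy aldehyde may be sluggish. That would leave time for α-ketol ring expansion or retro-aldol ring opening of the aldehyde. The fallback sets out from 8 and comes back at 11, and it never passes through a hydroxy aldehyde.
- IBX oxidation of 8 gives the epoxy aldehyde F4.
- The Ohira–Bestmann reagent with K2CO3 in MeOH gives the epoxy alkyne F5.
- Aqueous HClO4 opens F5 at C5, because the propargylic C6 position is disfavoured for cation development, and gives the alkynyl diol F6.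
- Hydrostannation catalysed by PdCl2(PPh3)2 with Bu3SnH places tin on the unhindered terminus and gives the (E)-vinylstannane F7.
- I2 converts F7 into 11 with retention.

Further compounds
F1 | step 21 | ethyl ester of enynoic acid 31 | CC1=C(C#C/C(C)=C/C=C/C=C/C=C(C)/C#C/C=C(\C(=O)OCC)/C=C/[C@@]2(O)C(C)(C)C[C@H](O)C[C@@]2(C)O)C(C)(C)C[C@H](O)C1
F2 | step 12 | 1,2-bis(trimethylsilyl) ether of 14 | C[Si](C)(C)/C=C(\C(=O)OCC)/C=C/[C@@]1(O[Si](C)(C)C)C(C)(C)C[C@H](O[Si](C)(C)C(C)(C)C)C[C@@]1(C)O[Si](C)(C)C
F3 | step 12 | 1,2-bis(trimethylsilyl) ether of 15 | I/C=C(\C(=O)OCC)/C=C/[C@@]1(O[Si](C)(C)C)C(C)(C)C[C@H](O[Si](C)(C)C(C)(C)C)C[C@@]1(C)O[Si](C)(C)C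
F4 | step 9 | 4-(tert-butyldimethylsilyloxy)-2,2,6-trimethyl-7-oxabicyclo[4.1.0]heptane-1-carbaldehyde, oxirane cis to the silyloxy group | O=C[C@@]12C(C)(C)C[C@H](O[Si](C)(C)C(C)(C)C)C[C@]1(C)O2
F5 | step 9 | 1-ethynyl analogue of F4 (epoxy alkyne) | C#C[C@@]12C(C)(C)C[C@H](O[Si](C)(C)C(C)(C)C)C[C@]1(C)O2
F6 | step 9 | 4-(tert-butyldimethylsilyloxy)-1-ethynyl-2,6,6-trimethylcyclohexane-1,2-diol with the ring configuration of 11 | C#C[C@@]1(O)C(C)(C)C[C@H](O[Si](C)(C)C(C)(C)C)C[C@@]1(C)O
F7 | step 9 | (E)-2-(tributylstannyl)ethenyl analogue of 11 | CCCC[Sn](CCCC)(CCCC)/C=C/[C@@]1(O)C(C)(C)C[C@H](O[Si](C)(C)C(C)(C)C)C[C@@]1(C)O
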